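The C2–C3 bond of the flavanone is the one disconnection on which the route depends, and ring C is traced back to a racemic 2-aryl-4-methylene-4H-1,3-benzodioxine. The feature exploited is that C2 lies between the ring oxygen O1 and C1' of ring B, whose para oxygen on C4' can share positive charge, so C2 ionises readily to an oxocarbenium ion, while C3 and C4 are stored as the enol ether of a ring A aryl methyl ketone. A chiral N-triflylphosphoramide should turn this enol acetal, in one enantioconvergent [1,3] O-to-C shift, into ring C with the new C2–C3 bond and the (S)-centre. The precursor is a tris-TBS enol acetal assembled from a prenylated salicylic acid and a prenylated benzaldehyde.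

Key step: step 11

Assumption: the target is read as the (2S)-flavanone; which antipode of the catalyst gives (S) cannot be predicted, so this is to be established on the first run.

Remark on the precursor: the three phenols are carried as hindered TBS ethers, while the carboxyl and 2-hydroxyl that build the acetal are silylated only transiently as TMS groups. A silyl ether on O4' is a moderate para donor, enough to direct ionisation to C2 but too weak to let the product re-ionise, and a bulky silyl group resists transfer to the catalyst anion. The acetal is left racemic on purpose, because C2 becomes planar in the key step.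

Abbreviations: TBS = tert-butyldimethylsilyl; TMS = trimethylsilyl; prenyl = 3-methylbut-2-en-1-yl.

Step 1
Reactants: 1 2-methylbut-3-en-2-ol
Product: 2 tert-butyl 2-methylbut-3-en-2-yl carbonate
Conditions: n-BuLi, THF, −78 °C; Boc2O, −78 °C → rt
Reagents that add atoms: di-tert-butyl dicarbonate, CC(C)(C)OC(=O)OC(=O)OC(C)(C)C
Why: O-acylation of the lithium alkoxide of a tertiary alcohol with Boc2O is a standard carbonate synthesis and supplies the ionisable 1,1-dimethylallyl donor needed for both halves.

Step 2
Reactants: 3 3,4-dihydroxybenzaldehyde; 2 tert-butyl 2-methylbut-3-en-2-yl carbonate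
Product: 4 3-hydroxy-4-[(2-methylbut-3-en-2-yl)oxy]benzaldehyde
Conditions: Pd(PPh3)4 (2 mol%), 4 Å MS, THF, 0 °C
Reagents that add atoms: none
Why: Tsuji–Trost O-allylation, in which decarboxylative ionisation of 2 gives a 1,1-dimethylallyl palladium cation and tert-butoxide, the base removes only the more acidic 4-OH (para to the formyl group), and the phenoxide attacks the more substituted allyl terminus under kinetic control to give the tertiary ether.

Step 3
Reactants: 4 3-hydroxy-4-[(2-methylbut-3-en-2-yl)oxy]benzaldehyde
Product: 5 3,4-dihydroxy-5-(3-methylbut-2-en-1-yl)benzaldehyde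
Conditions: PhNEt2, 130 °C, Ar
Reagents that add atoms: none
Why: aromatic Claisen rearrangement, in which the [3,3] shift can end only at C5, the single free ortho position of the 4-oxygen, and the 1,1-dimethylallyl group is inverted to a prenyl group before rearomatisation.

Step 4
Reactants: 5 3,4-dihydroxy-5-(3-methylbut-2-en-1-yl)benzaldehyde
Product: 6 3,4-bis(TBSO)-5-prenylbenzaldehyde
Conditions: TBSCl, imidazole, DMAP (cat.), DMF, 0 °C → rt
Reagents that add atoms: tert-butyldimethylsilyl chloride, CC(C)(C)[Si](C)(C)Cl
Why: standard imidazole-mediated silylation of both catechol hydroxyls gives aryl silyl ethers that should tolerate the silyl triflate, the titanium reagent and the chiral acid used later and that leave together with fluoride at the end.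

Step 5
Reactants: 7 methyl 2,4-dihydroxybenzoate; 2 tert-butyl 2-methylbut-3-en-2-yl carbonate
Product: 8 methyl 2-hydroxy-4-[(2-methylbut-3-en-2-yl)oxy]benzoate
Conditions: Pd(PPh3)4 (2 mol%), 4 Å MS, THF, 0 °C
Reagents that add atoms: none
Why: the same Tsuji–Trost O-allylation, selective here because the 2-OH is locked in a hydrogen bond to the ester carbonyl, so only the 4-OH is deprotonated and alkylated at the tertiary allyl terminus.

Step 6
Reactants: 8 methyl 2-hydroxy-4-[(2-methylbut-3-en-2-yl)oxy]benzoate
Product: 9 methyl 2,4-dihydroxy-3-(3-methylbut-2-en-1-yl)benzoate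
Conditions: PhNEt2, 130 °C, Ar
Reagents that add atoms: none
Why: aromatic Claisen rearrangement, expected to favour C3 over C5 because the chelate ring of the salicylate places the higher bond order in the C3–C4 bond, as is usual for 4-allyloxy-2-hydroxyaryl carbonyl compounds; any C5 isomer should be separable by chromatography.

Step 7
Reactants: 9 methyl 2,4-dihydroxy-3-(3-methylbut-2-en-1-yl)benzoate
Product: 10 2,4-dihydroxy-3-(3-methylbut-2-en-1-yl)benzoic acid
Conditions: KOH, MeOH/H2O, 70 °C, Ar; then 1 M HCl, 0 °C, to pH 3
Reagents that add atoms: potassium hydroxide, [K+].[OH-]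
Why: saponification of the methyl ester is standard and is placed before silylation because aryl silyl ethers would not survive hydroxide, while the prenyl group is inert to base and to brief cold acidification.

Step 8
Reactants: 10 2,4-dihydroxy-3-(3-methylbut-2-en-1-yl)benzoic acid
Product: 12 4-(TBSO)-2-hydroxy-3-prenylbenzoic acid, via bis-TBS silyl ester 11 (not isolated)
Conditions: TBSCl (2.3 equiv), imidazole, DMF, 0 °C → rt; then AcOH/THF/H2O, rt
Reagents that add atoms: tert-butyldimethylsilyl chloride, CC(C)(C)[Si](C)(C)Cl
Why: silylation should take the carboxyl group and the free 4-OH but not the chelated 2-OH flanked by the prenyl group, and the labile silyl ester is then hydrolysed selectively by dilute acetic acid, which leaves the aryl silyl ether in place.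

Step 9
Reactants: 12 4-(TBSO)-2-hydroxy-3-prenylbenzoic acid; 6 3,4-bis(TBSO)-5-prenylbenzaldehyde
Product: 14 rac-2-[3,4-bis(TBSO)-5-prenylphenyl]-7-(TBSO)-8-prenyl-4H-1,3-benzodioxin-4-one, via bis-TMS salicylate 13 (not isolated)
Conditions: HMDS, TMSCl (cat.), THF, 60 °C, then evaporation; 6, TMSOTf (20 mol%), 2,6-di-tert-butyl-4-methylpyridine (10 mol%), CH2Cl2, −78 °C; pyridine quench
Reagents that add atoms: none
Why: silyl-transfer acetalisation of the kind used to make 1,3-dioxan-4-ones from bis-silylated hydroxy acids, in which TMSOTf activates the aldehyde, the silyl ether and silyl ester oxygens of 13 add in turn and hexamethyldisiloxane is expelled, while the hindered pyridine traps stray triflic acid that could attack the prenyl groups.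

Step 10
Reactants: 14 rac-2-[3,4-bis(TBSO)-5-prenylphenyl]-7-(TBSO)-8-prenyl-4H-1,3-benzodioxin-4-one
Product: 15 rac-2-[3,4-bis(TBSO)-5-prenylphenyl]-7-(TBSO)-4-methylidene-8-prenyl-4H-1,3-benzodioxine
Conditions: Cp2TiMe2 (2.5 equiv), toluene, 65 °C, dark; hexane, filtration through Et3N-treated basic Al2O3; used at once
Reagents that add atoms: dimethyltitanocene, C[Ti](C)(C1C=CC=C1)C1C=CC=C1
Why: Petasis methylenation, in which thermally formed Cp2Ti=CH2 converts the lactone carbonyl into the exocyclic enol ether through an oxatitanacyclobutane, as in the methylenation of 1,3-dioxan-4-ones, without the nucleophilic addition that would open the acylal and without touching silyl ethers or trisubstituted alkenes.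

Step 11
Reactants: 15 rac-2-[3,4-bis(TBSO)-5-prenylphenyl]-7-(TBSO)-4-methylidene-8-prenyl-4H-1,3-benzodioxine
Product: 16 (2S)-2-[3,4-bis(TBSO)-5-prenylphenyl]-7-(TBSO)-8-prenyl-2,3-dihydro-4H-chromen-4-one
Conditions: 3,3'-bis(2,4,6-triisopropylphenyl)-1,1'-binaphthyl-2,2'-diyl N-(trifluoromethylsulfonyl)phosphoramide (5 mol%, antipode that gives (S)-16), 5 Å MS, toluene, −40 °C; Et3N quench
Reagents that add atoms: none
Why: Proposed new method: the chiral acid protonates the enol-ether oxygen O3 of 15 and the C2–O3 bond breaks heterolytically, since the cation left at C2 is shared with O1 and, through ring B, with the silyloxy oxygen on C4' para to C1', while the departing fragment is the neutral enol of the ring A aryl methyl ketone, still tied to the cation through ring A and hydrogen-bonded to the phosphoramide anion; its terminal carbon (the future C3) then bonds to C2 and the protonated ketone hands the proton back to the catalyst. The closest known reaction types are the aluminium-Lewis-acid-mediated Petasis–Ferrier conversion of 2-substituted 4-methylene-1,3-dioxanes into tetrahydropyran-4-ones and the aza variant run with chiral BINOL phosphoric acids on hemiaminal vinyl ethers, neither of which covers a benzo-fused aryl acetal or an enantioselective all-oxygen case. Ring C closes by a 6-(enolendo)-endo-trig attack, the C3=C4 enol bond and the O1=C2 oxocarbenium bond both lying inside the new ring. The C2 stereocentre is set by the catalyst alone, because ionisation makes C2 planar, so both enantiomers of 15 enter the same contact ion pair, in which the 3,3'-aryl groups of the anion should block one face of the (E)-oxocarbenium ion and the anion-bound enol attacks the other to give (S). The step needs C-attack instead of O-return, enol attack faster than Prins-type capture of the cation by the 8-prenyl alkene or by moisture, and a product that does not re-ionise; the high nucleophilicity of the enol, its six-membered tether to C2, the irreversibility of ketone formation (O-return only regenerates 15) and the moderate donor strength of the hindered 4'-silyl ether should secure this.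

Step 12
Reactants: 16 (2S)-2-[3,4-bis(TBSO)-5-prenylphenyl]-7-(TBSO)-8-prenyl-2,3-dihydro-4H-chromen-4-one
Product: 17 (2S)-2-[3,4-dihydroxy-5-(3-methylbut-2-en-1-yl)phenyl]-7-hydroxy-8-(3-methylbut-2-en-1-yl)-2,3-dihydro-4H-chromen-4-one
Conditions: Et3N·3HF (excess), THF, 0 °C → rt; pH 7 phosphate buffer work-up
Reagents that add atoms: none
Why: fluoride-mediated cleavage of the three aryl silyl ethers under buffered, nearly neutral conditions avoids the base-induced ring opening to the chalcone that would racemise C2 of a 4'-hydroxyflavanone, and it leaves the prenyl groups untouched.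

Compound list
1 | 2-methylbut-3-en-2-ol | C=CC(C)(C)O | starting material
2 | tert-butyl 2-methylbut-3-en-2-yl carbonate | C=CC(C)(C)OC(=O)OC(C)(C)C | intermediate
3 | 3,4-dihydroxybenzaldehyde | O=Cc1ccc(O)c(O)c1 | starting material
4 | 3-hydroxy-4-[(2-methylbut-3-en-2-yl)oxy]benzaldehyde | O=Cc1ccc(OC(C)(C)C=C)c(O)c1 | intermediate
5 | 3,4-dihydroxy-5-(3-methylbut-2-en-1-yl)benzaldehyde | O=Cc1cc(O)c(O)c(CC=C(C)C)c1 | intermediate
6 | 3,4-bis[(tert-butyldimethylsilyl)oxy]-5-(3-methylbut-2-en-1-yl)benzaldehyde | O=Cc1cc(CC=C(C)C)c(O[Si](C)(C)C(C)(C)C)c(O[Si](C)(C)C(C)(C)C)c1 | intermediate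
7 | methyl 2,4-dihydroxybenzoate | COC(=O)c1ccc(O)cc1O | starting material
8 | methyl 2-hydroxy-4-[(2-methylbut-3-en-2-yl)oxy]benzoate | COC(=O)c1ccc(OC(C)(C)C=C)cc1O | intermediate
9 | methyl 2,4-dihydroxy-3-(3-methylbut-2-en-1-yl)benzoate | COC(=O)c1ccc(O)c(CC=C(C)C)c1O | intermediate
10 | 2,4-dihydroxy-3-(3-methylbut-2-en-1-yl)benzoic acid | CC(C)=CCc1c(O)ccc(C(=O)O)c1O | intermediate
11 | tert-butyldimethylsilyl 4-[(tert-butyldimethylsilyl)oxy]-2-hydroxy-3-(3-methylbut-2-en-1-yl)benzoate (not isolated) | CC(C)=CCc1c(O[Si](C)(C)C(C)(C)C)ccc(C(=O)O[Si](C)(C)C(C)(C)C)c1O | intermediate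
12 | 4-[(tert-butyldimethylsilyl)oxy]-2-hydroxy-3-(3-methylbut-2-en-1-yl)benzoic acid | CC(C)=CCc1c(O[Si](C)(C)C(C)(C)C)ccc(C(=O)O)c1O | intermediate
13 | trimethylsilyl 4-[(tert-butyldimethylsilyl)oxy]-3-(3-methylbut-2-en-1-yl)-2-[(trimethylsilyl)oxy]benzoate (not isolated) | CC(C)=CCc1c(O[Si](C)(C)C(C)(C)C)ccc(C(=O)O[Si](C)(C)C)c1O[Si](C)(C)C | intermediate
14 | rac-2-{3,4-bis[(tert-butyldimethylsilyl)oxy]-5-(3-methylbut-2-en-1-yl)phenyl}-7-[(tert-butyldimethylsilyl)oxy]-8-(3-methylbut-2-en-1-yl)-4H-1,3-benzodioxin-4-one | O=C1OC(c2cc(CC=C(C)C)c(O[Si](C)(C)C(C)(C)C)c(O[Si](C)(C)C(C)(C)C)c2)Oc2c(CC=C(C)C)c(O[Si](C)(C)C(C)(C)C)ccc21 | intermediate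
15 | rac-2-{3,4-bis[(tert-butyldimethylsilyl)oxy]-5-(3-methylbut-2-en-1-yl)phenyl}-7-[(tert-butyldimethylsilyl)oxy]-4-methylidene-8-(3-methylbut-2-en-1-yl)-4H-1,3-benzodioxine | C=C1OC(c2cc(CC=C(C)C)c(O[Si](C)(C)C(C)(C)C)c(O[Si](C)(C)C(C)(C)C)c2)Oc2c(CC=C(C)C)c(O[Si](C)(C)C(C)(C)C)ccc21 | intermediate
16 | (2S)-2-{3,4-bis[(tert-butyldimethylsilyl)oxy]-5-(3-methylbut-2-en-1-yl)phenyl}-7-[(tert-butyldimethylsilyl)oxy]-8-(3-methylbut-2-en-1-yl)-2,3-dihydro-4H-chromen-4-one | CC(C)=CCc1cc([C@@H]2CC(=O)c3ccc(O[Si](C)(C)C(C)(C)C)c(CC=C(C)C)c3O2)cc(O[Si](C)(C)C(C)(C)C)c1O[Si](C)(C)C(C)(C)C | intermediate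
17 | (2S)-2-[3,4-dihydroxy-5-(3-methylbut-2-en-1-yl)phenyl]-7-hydroxy-8-(3-methylbut-2-en-1-yl)-2,3-dihydro-4H-chromen-4-one | CC(C)=CCc1cc([C@@H]2CC(=O)c3ccc(O)c(CC=C(C)C)c3O2)cc(O)c1O | target

Total step count: 12.
Longest linear sequence: 9 steps (steps 1, 5, 6, 7, 8, 9, 10, 11, 12).

Steps most likely to fail

Risk 1, step 11 (new method). What may go wrong:
- weak facial selection in the ion pair;
- C-protonation of the enol ether followed by hydrolysis on traces of water;
- capture of the cation by the 8-prenyl alkene once the enol has tautomerised to the ketone;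
- slow acid-mediated re-ionisation of the product at C2 that erodes the enantiomeric purity.

The fallback uses known chemistry, sets out from 10 and 6 and returns at 16; it also bypasses steps 9 and 10. Acid 10 is treated with MeLi (5 equiv, THF, 0 °C; addition to the lithium carboxylate) to give the methyl ketone 1-[2,4-dihydroxy-3-(3-methylbut-2-en-1-yl)phenyl]ethan-1-one F1. Its unchelated 4-OH is silylated (TBSCl, imidazole, DMF) to give 1-[4-(TBSO)-2-hydroxy-3-prenylphenyl]ethan-1-one F2. Condensation of F2 with 6 under pyrrolidine (MeCN, 4 Å MS, 50 °C; enamine aldol condensation then oxa-Michael closure, the Kabbe-type flavanone synthesis) should give the racemic tris-TBS flavanone F3. Preparative chromatography on an amylose tris(3,5-dimethylphenylcarbamate) phase then delivers the (S)-enantiomer 16. The unwanted enantiomer can be re-equilibrated through the chalcone with the same amine and recycled.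

Risk 2, step 6. What may go wrong: migration of the allyl group to C5 in competition with C3, and thermal loss of the tertiary allyl group as isoprene. The fallback sets out from 7 and returns at 9, and it blocks C5 first. Bromination of 7 (NBS, MeCN, 0 °C) should give methyl 5-bromo-2,4-dihydroxybenzoate F4. O-alkylation with 2 as in step 5 gives methyl 5-bromo-2-hydroxy-4-[(2-methylbut-3-en-2-yl)oxy]benzoate F5. The Claisen shift (PhNEt2, 130 °C) can then end only at C3 and gives methyl 5-bromo-2,4-dihydroxy-3-(3-methylbut-2-en-1-yl)benzoate F6. Palladium-catalysed formate hydrodebromination (Pd(OAc)2, PPh3, HCO2H, Et3N, DMF, 70 °C) removes the blocking group to give 9.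

Risk 3, step 2 (the same concern, in milder form, applies to step 5). What may go wrong: re-ionisation of the kinetic tertiary ether at palladium with drift to the linear prenyl ether, or alkylation of both catechol oxygens. The fallback sets out from 3 and returns at 4. Copper-catalysed propargylic etherification of 3 with 3-chloro-3-methylbut-1-yne (CuCl2·2H2O cat., DBU, MeCN, 0 °C) can deliver only the tertiary ether and should give 3-hydroxy-4-[(2-methylbut-3-yn-2-yl)oxy]benzaldehyde F7. Semi-hydrogenation (H2, Pd/CaCO3 poisoned with Pb(OAc)2, quinoline, EtOAc) then gives 4.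

Further compounds
F1 | step 11 | 1-[2,4-dihydroxy-3-(3-methylbut-2-en-1-yl)phenyl]ethan-1-one | CC(=O)c1ccc(O)c(CC=C(C)C)c1O
F2 | step 11 | 1-{4-[(tert-butyldimethylsilyl)oxy]-2-hydroxy-3-(3-methylbut-2-en-1-yl)phenyl}ethan-1-one | CC(=O)c1ccc(O[Si](C)(C)C(C)(C)C)c(CC=C(C)C)c1O
F3 | step 11 | rac-2-{3,4-bis[(tert-butyldimethylsilyl)oxy]-5-(3-methylbut-2-en-1-yl)phenyl}-7-[(tert-butyldimethylsilyl)oxy]-8-(3-methylbut-2-en-1-yl)-2,3-dihydro-4H-chromen-4-one | CC(C)=CCc1cc(C2CC(=O)c3ccc(O[Si](C)(C)C(C)(C)C)c(CC=C(C)C)c3O2)cc(O[Si](C)(C)C(C)(C)C)c1O[Si](C)(C)C(C)(C)C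
F4 | step 6 | methyl 5-bromo-2,4-dihydroxybenzoate | COC(=O)c1cc(Br)c(O)cc1O
F5 | step 6 | methyl 5-bromo-2-hydroxy-4-[(2-methylbut-3-en-2-yl)oxy]benzoate | COC(=O)c1cc(Br)c(OC(C)(C)C=C)cc1O
F6 | step 6 | methyl 5-bromo-2,4-dihydroxy-3-(3-methylbut-2-en-1-yl)benzoate | COC(=O)c1cc(Br)c(O)c(CC=C(C)C)c1O
F7 | step 2 | 3-hydroxy-4-[(2-methylbut-3-yn-2-yl)oxy]benzaldehyde | O=Cc1ccc(OC(C)(C)C#C)c(O)c1
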